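The route rests on disconnecting the single bond between the exocyclic methine carbon on C5 of the butenolide and the neighbouring diene CH. The key step exploits the Z-γ-ylidenebutenolide ring itself: its O1–C5 bond and exocyclic C5=CH alkene are the imprint of a 5-exo-dig carboxylate addition to an alkyne, so the methine carbon can enter as a terminal acetylide. One operation, a Sonogashira coupling with in-flask lactonisation, joins (Z)-3-methylpent-2-en-4-ynoic acid to an E-iodoalkene that carries the sclareolide-derived decalin and the free hydroxymethyl group. It forms the C–C bond, the lactone ring and the Z-exocyclic alkene together.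

Key step: step 7

Remark: the decalin is numbered as a labdane (stereocentres C5 and C10, alkene C8=C9); the 5S,10S configuration written in the target SMILES is that of natural (+)-sclareolide, so both stereocentres are taken from the starting material and only have to be kept.

Step 1
Reactants: 1 (+)-sclareolide, (3aR,5aS,9aS,9bR)-3a,6,6,9a-tetramethyldecahydronaphtho[2,1-b]furan-2(1H)-one
Product: 2 methyl 2-[(4aS,8aS)-2,5,5,8a-tetramethyl-3,4,4a,5,6,7,8,8a-octahydronaphthalen-1-yl]acetate
Conditions: conc. H2SO4, MeOH, reflux; purification on AgNO3-impregnated silica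
Reagents that add atoms: methanol CO
Why: Acid-mediated ionisation of the tertiary lactone C8–O bond followed by E1 proton loss under equilibrating conditions should settle the alkene mainly in the tetrasubstituted C8=C9 position while the liberated acid undergoes Fischer esterification; C5 and C10 are remote from the cation and are kept, and minor C7=C8 and exocyclic isomers are expected to separate on AgNO3-impregnated silica.

Step 2
Reactants: 2 methyl 2-[(4aS,8aS)-2,5,5,8a-tetramethyl-3,4,4a,5,6,7,8,8a-octahydronaphthalen-1-yl]acetate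
Product: 3 2-[(4aS,8aS)-2,5,5,8a-tetramethyl-3,4,4a,5,6,7,8,8a-octahydronaphthalen-1-yl]ethan-1-ol
Conditions: LiAlH4, THF, 0 °C to rt; aq NaOH work-up
Reagents that add atoms: none
Why: LiAlH4 reduction of the ester to the primary alcohol, to which the isolated tetrasubstituted alkene is inert.

Step 3
Reactants: 3 2-[(4aS,8aS)-2,5,5,8a-tetramethyl-3,4,4a,5,6,7,8,8a-octahydronaphthalen-1-yl]ethan-1-ol
Product: 4 2-[(4aS,8aS)-2,5,5,8a-tetramethyl-3,4,4a,5,6,7,8,8a-octahydronaphthalen-1-yl]ethyl bromide
Conditions: CBr4, PPh3, CH2Cl2, 0 °C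
Reagents that add atoms: carbon tetrabromide BrC(Br)(Br)Br
Why: Appel bromination, an SN2 displacement of the alkoxyphosphonium ion by bromide under neutral conditions that leave the alkene untouched.

Step 4
Reactants: 4 2-[(4aS,8aS)-2,5,5,8a-tetramethyl-3,4,4a,5,6,7,8,8a-octahydronaphthalen-1-yl]ethyl bromide, 5 3-(trimethylsilyl)prop-2-yn-1-ol
Product: 9 (2E)-4-[(4aS,8aS)-2,5,5,8a-tetramethyl-3,4,4a,5,6,7,8,8a-octahydronaphthalen-1-yl]-2-[(trimethylsilyl)methylidene]butan-1-ol, via Grignard reagent 6 (not isolated), via bromomagnesium alkoxide 7 (not isolated), via oxamagnesole chelate 8 (not isolated)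
Conditions: 4, Mg, Et2O, reflux; separately 5, EtMgBr (1.0 equiv), Et2O, 0 °C; combine, CuI (10 mol %), Et2O, 0 °C to reflux; then sat. aq NH4Cl
Reagents that add atoms: none
Why: Copper-catalysed anti-carbomagnesiation of a propargylic magnesium alkoxide: the alkyl group of 6 should add to C2 and magnesium to the silicon-bearing C3, where it is locked cis to the CH2O arm in five-membered chelate 8 (any syn adduct of the configurationally labile α-silyl alkenylmagnesium can drain into it), so protonolysis leaves silicon trans to CH2OH and cis to the new chain, the E geometry.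

Step 5
Reactants: 9 (2E)-4-[(4aS,8aS)-2,5,5,8a-tetramethyl-3,4,4a,5,6,7,8,8a-octahydronaphthalen-1-yl]-2-[(trimethylsilyl)methylidene]butan-1-ol
Product: 10 (2E)-2-(iodomethylidene)-4-[(4aS,8aS)-2,5,5,8a-tetramethyl-3,4,4a,5,6,7,8,8a-octahydronaphthalen-1-yl]butan-1-ol
Conditions: NIS, MeCN/ClCH2CN, 0 °C
Reagents that add atoms: N-iodosuccinimide O=C1CCC(=O)N1I
Why: Electrophilic ipso-iododesilylation through a β-silyl cation, which should proceed with retention of the E geometry and faster than any attack on the isolated tetrasubstituted alkene because only the vinylsilane can lose the silyl group irreversibly.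

Step 6
Reactants: 11 (2Z)-3-methylpent-2-en-4-yn-1-ol
Product: 13 (2Z)-3-methylpent-2-en-4-ynoic acid, via enynal 12 (not isolated)
Conditions: CrO3, aq H2SO4, acetone, 0 °C
Reagents that add atoms: water O
Why: Jones oxidation of the primary allylic alcohol through enynal 12 and its hydrate; brief exposure at 0 °C should keep the Z alkene and the terminal alkyne.

Step 7
Reactants: 10 (2E)-2-(iodomethylidene)-4-[(4aS,8aS)-2,5,5,8a-tetramethyl-3,4,4a,5,6,7,8,8a-octahydronaphthalen-1-yl]butan-1-ol, 13 (2Z)-3-methylpent-2-en-4-ynoic acid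
Product: 15 (5Z)-5-{(2E)-3-(hydroxymethyl)-5-[(4aS,8aS)-2,5,5,8a-tetramethyl-3,4,4a,5,6,7,8,8a-octahydronaphthalen-1-yl]pent-2-en-1-ylidene}-4-methylfuran-2(5H)-one, via dienynoic acid 14 (not isolated)
Conditions: Pd(PPh3)4 (5 mol %), CuI (10 mol %), Et3N (3 equiv), degassed MeCN, 25 to 50 °C, 13 added slowly
Reagents that add atoms: none
Why: Oxidative addition of iodide 10 to zerovalent palladium, transmetallation with the copper acetylide of 13 and reductive elimination give dienynoic acid 14 (Sonogashira coupling); its triethylammonium carboxylate then adds to the metal-activated alkyne and is protodemetallated, as in the known tandem cross-coupling–lactonisation route to Z-γ-alkylidenebutenolides. The butenolide ring closes in the 5-exo-dig mode, the carboxylate oxygen attacking the alkyne carbon next to the methyl-bearing alkene carbon. No stereocentre is formed; the Z geometry of the new exocyclic alkene follows from anti addition of oxygen and hydrogen across the alkyne and is also the less strained isomer beside the 4-methyl group. The step needs coupling to outrun cyclisation of free 13, which slow addition of 13 and the acidity of its conjugated alkyne C–H should secure, and 5-exo over 6-endo closure, which the Z-enoate geometry and soft-metal activation favour. The 2Z alkene of 13 holds the carboxylate over the alkyne, while the 6E geometry inherited from 10 keeps the hydroxymethyl group trans to the alkyne, so furan formation by the alcohol is excluded; C5 and C10 are untouched.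

Compound list
1 | (+)-sclareolide, (3aR,5aS,9aS,9bR)-3a,6,6,9a-tetramethyldecahydronaphtho[2,1-b]furan-2(1H)-one | O=C1C[C@H]2[C@](C)(O1)CC[C@H]3C(C)(C)CCC[C@]23C | starting material
2 | methyl 2-[(4aS,8aS)-2,5,5,8a-tetramethyl-3,4,4a,5,6,7,8,8a-octahydronaphthalen-1-yl]acetate | COC(=O)CC1=C(C)CC[C@H]2C(C)(C)CCC[C@]12C | intermediate
3 | 2-[(4aS,8aS)-2,5,5,8a-tetramethyl-3,4,4a,5,6,7,8,8a-octahydronaphthalen-1-yl]ethan-1-ol | OCCC1=C(C)CC[C@H]2C(C)(C)CCC[C@]12C | intermediate
4 | 2-[(4aS,8aS)-2,5,5,8a-tetramethyl-3,4,4a,5,6,7,8,8a-octahydronaphthalen-1-yl]ethyl bromide | BrCCC1=C(C)CC[C@H]2C(C)(C)CCC[C@]12C | intermediate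
5 | 3-(trimethylsilyl)prop-2-yn-1-ol | C[Si](C)(C)C#CCO | starting material
6 | {2-[(4aS,8aS)-2,5,5,8a-tetramethyl-3,4,4a,5,6,7,8,8a-octahydronaphthalen-1-yl]ethyl}magnesium bromide | Br[Mg]CCC1=C(C)CC[C@H]2C(C)(C)CCC[C@]12C | intermediate
7 | bromomagnesium 3-(trimethylsilyl)prop-2-yn-1-olate | C[Si](C)(C)C#CCO[Mg]Br | intermediate
8 | 4-{2-[(4aS,8aS)-2,5,5,8a-tetramethyl-3,4,4a,5,6,7,8,8a-octahydronaphthalen-1-yl]ethyl}-3-(trimethylsilyl)-2,5-dihydro-1,2-oxamagnesole | C[Si](C)(C)C1=C(CCC2=C(C)CC[C@H]3C(C)(C)CCC[C@]23C)CO[Mg]1 | intermediate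
9 | (2E)-4-[(4aS,8aS)-2,5,5,8a-tetramethyl-3,4,4a,5,6,7,8,8a-octahydronaphthalen-1-yl]-2-[(trimethylsilyl)methylidene]butan-1-ol | C[Si](C)(C)/C=C(/CO)CCC1=C(C)CC[C@H]2C(C)(C)CCC[C@]12C | intermediate
10 | (2E)-2-(iodomethylidene)-4-[(4aS,8aS)-2,5,5,8a-tetramethyl-3,4,4a,5,6,7,8,8a-octahydronaphthalen-1-yl]butan-1-ol | I/C=C(/CO)CCC1=C(C)CC[C@H]2C(C)(C)CCC[C@]12C | intermediate
11 | (2Z)-3-methylpent-2-en-4-yn-1-ol | C#C/C(C)=C\CO | starting material
12 | (2Z)-3-methylpent-2-en-4-ynal | C#C/C(C)=C\C=O | intermediate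
13 | (2Z)-3-methylpent-2-en-4-ynoic acid | C#C/C(C)=C\C(=O)O | intermediate
14 | (2Z,6E)-7-(hydroxymethyl)-3-methyl-9-[(4aS,8aS)-2,5,5,8a-tetramethyl-3,4,4a,5,6,7,8,8a-octahydronaphthalen-1-yl]nona-2,6-dien-4-ynoic acid | OC(=O)/C=C(C)\C#C/C=C(/CO)CCC1=C(C)CC[C@H]2C(C)(C)CCC[C@]12C | intermediate
15 | (5Z)-5-{(2E)-3-(hydroxymethyl)-5-[(4aS,8aS)-2,5,5,8a-tetramethyl-3,4,4a,5,6,7,8,8a-octahydronaphthalen-1-yl]pent-2-en-1-ylidene}-4-methylfuran-2(5H)-one | CC1=CC(=O)O/C1=C\C=C(\CO)CCC1=C(C)CC[C@H]2C(C)(C)CCC[C@]12C | target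

Total steps: 7. Longest linear sequence: 6 (steps 1, 2, 3, 4, 5 and 7).

Steps most likely to fail

Step 7. The terminal enynoic acid may cycloisomerise on copper or palladium before it is coupled. The carboxylate may instead add to the alkyne while it is activated by the vinylpalladium iodide, which would place the diene trans to the ring oxygen. Closure may also go 6-endo to a pyranone. The fallback separates bond formation from ring closure; it sets out from 13 and 10 and comes back at 15. Acid 13 would be converted with MeI and K2CO3 in DMF into methyl (2Z)-3-methylpent-2-en-4-ynoate F1, which cannot lactonise. Sonogashira coupling of F1 with 10 (Pd(PPh3)4, CuI, Et3N) should give methyl dienynoate F2. Hydrolysis with LiOH in THF/H2O would release acid 14, now isolated, and AgNO3-catalysed 5-exo-dig lactonisation should close it to 15 with the Z geometry.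

Step 4. The carbomagnesiation may stall at the hindered silyl alkyne, add with the opposite regiochemistry or fail to converge on the chelate, and Grignard formation may be eroded by Wurtz coupling. The fallback builds the same alkene by a metallacycle in which hydrogen and CH2OH are forced to be cis; it sets out from 4 and comes back at 9. Alkylation of LiC≡CSiMe3 with 4 in THF/DMPU would give silylalkyne F3. Ti(OiPr)4 and two equivalents of i-PrMgCl at −50 °C should convert it into titanium–alkyne complex F4. This complex is expected to insert monomeric formaldehyde at the carbon remote from silicon to give oxatitanacyclopentene F5, and aqueous hydrolysis would deliver 9.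

Step 1. Equilibration may stop at a mixture rich in the C7=C8 and exocyclic alkenes, or fall back to the lactone, leaving the C8=C9 ester hard to purify. The fallback fixes the alkene position by mechanism; it sets out from 1 and comes back at 3. Selenenylation of the lactone enolate (LiN(iPr)2, PhSeBr, THF, −78 °C) would give phenylselanyl lactone F6. H2O2 would oxidise it to selenoxide F7, whose syn-elimination towards the only β-hydrogen, on C9, gives the 9(11)-unsaturated butenolide F8. Dissolving-metal cleavage of its allylic C8–O bond (Li, liquid NH3/THF, −78 °C, then NH4Cl) and α-protonation of the resulting dienolate should give the C8=C9 acid F9. LiAlH4 reduction would then give 3.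

Further compounds
F1 | step 7 | methyl (2Z)-3-methylpent-2-en-4-ynoate | COC(=O)/C=C(C)\C#C
F2 | step 7 | methyl (2Z,6E)-7-(hydroxymethyl)-3-methyl-9-[(4aS,8aS)-2,5,5,8a-tetramethyl-3,4,4a,5,6,7,8,8a-octahydronaphthalen-1-yl]nona-2,6-dien-4-ynoate | COC(=O)/C=C(C)\C#C/C=C(/CO)CCC1=C(C)CC[C@H]2C(C)(C)CCC[C@]12C
F3 | step 4 | trimethyl{4-[(4aS,8aS)-2,5,5,8a-tetramethyl-3,4,4a,5,6,7,8,8a-octahydronaphthalen-1-yl]but-1-yn-1-yl}silane | C[Si](C)(C)C#CCCC1=C(C)CC[C@H]2C(C)(C)CCC[C@]12C
F4 | step 4 | 1,1-di(propan-2-yloxy)-2-{2-[(4aS,8aS)-2,5,5,8a-tetramethyl-3,4,4a,5,6,7,8,8a-octahydronaphthalen-1-yl]ethyl}-3-(trimethylsilyl)titanacycloprop-2-ene | CC(C)O[Ti]1(OC(C)C)C(CCC2=C(C)CC[C@H]3C(C)(C)CCC[C@]23C)=C1[Si](C)(C)C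
F5 | step 4 | 2,2-di(propan-2-yloxy)-4-{2-[(4aS,8aS)-2,5,5,8a-tetramethyl-3,4,4a,5,6,7,8,8a-octahydronaphthalen-1-yl]ethyl}-3-(trimethylsilyl)-2,5-dihydro-1,2-oxatitanole | CC(C)O[Ti]1(OC(C)C)OCC(CCC2=C(C)CC[C@H]3C(C)(C)CCC[C@]23C)=C1[Si](C)(C)C
F6 | step 1 | (3aR,5aS,9aS,9bR)-3a,6,6,9a-tetramethyl-1-(phenylselanyl)decahydronaphtho[2,1-b]furan-2(1H)-one, mixture at C1 | O=C1C([Se]c2ccccc2)[C@H]3[C@](C)(O1)CC[C@H]4C(C)(C)CCC[C@]34C
F7 | step 1 | (3aR,5aS,9aS,9bR)-3a,6,6,9a-tetramethyl-1-(phenylseleninyl)decahydronaphtho[2,1-b]furan-2(1H)-one, mixture at C1 and selenium | O=C1C([Se](=O)c2ccccc2)[C@H]3[C@](C)(O1)CC[C@H]4C(C)(C)CCC[C@]34C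
F8 | step 1 | (3aR,5aS,9aS)-3a,6,6,9a-tetramethyl-4,5,5a,6,7,8,9,9a-octahydronaphtho[2,1-b]furan-2(3aH)-one | O=C1C=C2[C@](C)(O1)CC[C@H]3C(C)(C)CCC[C@]23C
F9 | step 1 | 2-[(4aS,8aS)-2,5,5,8a-tetramethyl-3,4,4a,5,6,7,8,8a-octahydronaphthalen-1-yl]acetic acid | OC(=O)CC1=C(C)CC[C@H]2C(C)(C)CCC[C@]12C
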